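Ring A carries on neighbouring carbons C2 and C3 an arylethynyl group and the quinone methide carbon C7. Taken back to ketones, these become an aroylmethyl group on C2 and an aroyl group on C3, exactly the two pieces obtained by opening a CO–CH2 bond of 1,3-bis(4-methoxyphenyl)propane-1,3-dione. The route therefore inserts the C2–C3 aryne of ring A into that bond, which makes C2–CH2 and C3–C7 in a single operation and leaves one enolisable ketone for dehydration to the alkyne. The aryne comes from an ortho-silylaryl triflate that already holds the C1 methyl and C4 anisyl groups; aryllithium addition at C7 and demethylation with loss of water finish the synthesis.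

Key step: step 5

Remark: ring A is numbered C1 (methyl), C2 (alkynyl), C3 (carrying C7), C4 (aryl), C5-H, C6-H; the dienone ring on C7 is symmetrical, so the target has no stereocentre and no double-bond geometry to set.

Step 1
Reactants: 1 5-bromo-2-methylphenol; 2 4-methoxyphenylboronic acid
Product: 3 5-(4-methoxyphenyl)-2-methylphenol
Conditions: Pd(PPh3)4 (3 mol%), K2CO3, dioxane/H2O, 90 °C
Reagents that add atoms: none
Why: Suzuki–Miyaura coupling of an unhindered aryl bromide (oxidative addition to zerovalent palladium, transmetalation, reductive elimination) tolerates the free phenol under aqueous carbonate.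

Step 2
Reactants: 3 5-(4-methoxyphenyl)-2-methylphenol
Product: 4 5-(4-methoxyphenyl)-2-methylphenyl N-isopropylcarbamate
Conditions: i-PrNCO, Et3N (cat.), CH2Cl2, rt
Reagents that add atoms: isopropyl isocyanate, CC(C)N=C=O
Why: Base-catalysed addition of the phenol to the isocyanate gives a secondary carbamate, chosen over an N,N-dialkyl carbamate because it directs lithiation once N-silylated and is later removed under mild amine conditions.

Step 3
Reactants: 4 5-(4-methoxyphenyl)-2-methylphenyl N-isopropylcarbamate
Product: 8 3-(4-methoxyphenyl)-6-methyl-2-(trimethylsilyl)phenyl N-isopropylcarbamate, via N-silyl carbamate 5 (not isolated), via aryllithium 6 (not isolated), via bis-silyl carbamate 7 (not isolated)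
Conditions: Me3SiOTf, TMEDA, Et2O, 0 °C to rt; n-BuLi (2.2 equiv), TMEDA, −78 °C; Me3SiCl, −78 °C to rt; aq. NH4Cl
Reagents that add atoms: chlorotrimethylsilane, C[Si](C)(C)Cl
Why: Directed ortho-metalation: the in situ N-silylated carbamate directs n-BuLi/TMEDA to the only free ring position ortho to oxygen (between the oxygen and the aryl group), kinetic ring lithiation at −78 °C being preferred to lateral lithiation of the methyl group, and Me3SiCl traps the aryllithium before work-up hydrolyses the N–Si bond.

Step 4
Reactants: 8 3-(4-methoxyphenyl)-6-methyl-2-(trimethylsilyl)phenyl N-isopropylcarbamate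
Product: 10 3-(4-methoxyphenyl)-6-methyl-2-(trimethylsilyl)phenyl triflate, via silylphenol 9 (not isolated)
Conditions: DBU, Et2NH, MeCN, 40 °C; then PhNTf2, rt
Reagents that add atoms: N-phenylbis(trifluoromethanesulfonimide), O=S(=O)(N(c1ccccc1)S(=O)(=O)C(F)(F)F)C(F)(F)F
Why: DBU should cleave the secondary carbamate by E1cB elimination to the phenoxide and isopropyl isocyanate (scavenged by Et2NH as a urea), and the phenoxide is then O-triflated in the same flask under conditions mild enough to keep the aryl–silicon bond.

Step 5
Reactants: 10 3-(4-methoxyphenyl)-6-methyl-2-(trimethylsilyl)phenyl triflate; 11 1,3-bis(4-methoxyphenyl)propane-1,3-dione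
Product: 14 2-[4'-methoxy-2-(4-methoxybenzoyl)-4-methylbiphenyl-3-yl]-1-(4-methoxyphenyl)ethan-1-one, via aryne 12 (not isolated), via benzocyclobutenoxide 13 (not isolated)
Conditions: CsF (3 equiv), 11 (1.5 equiv), MeCN, 80 °C
Reagents that add atoms: none
Why: Fluoride attacks silicon of 10 and triflate leaves to give aryne 12; the cesium enolate of 11 adds through carbon to C2, the C3 aryl anion so formed attacks the neighbouring ketone carbonyl, and the strained alkoxide 13 opens by cleavage of the former CO–CH bond to the stabilised enolate of 14. The closest known reaction type is the acyl-alkylation of arynes from ortho-silylaryl triflates by insertion into a C–C sigma bond of a beta-dicarbonyl compound. The only ring formed is the transient four-membered ring of 13, closed in a 4-exo-trig mode and reopened in the same sequence, so no ring and no stereocentre persists. The step needs attack at C2 and not at C3: the sigma-withdrawing C4 aryl group should polarise the aryne so that C2 is the more electrophilic terminus and the charge developing at C3 is stabilised, the C1 methyl group does not oppose this, and the twisted aryl group shields C3 more than methyl shields C2. Because 11 is symmetrical either carbonyl leads to the same product, and its excess limits a second arylation of 14.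

Step 6
Reactants: 14 2-[4'-methoxy-2-(4-methoxybenzoyl)-4-methylbiphenyl-3-yl]-1-(4-methoxyphenyl)ethan-1-one
Product: 16 {4'-methoxy-3-[(4-methoxyphenyl)ethynyl]-4-methylbiphenyl-2-yl}(4-methoxyphenyl)methanone, via enol triflate 15 (not isolated)
Conditions: KN(SiMe3)2 (1.1 equiv), THF, −78 °C; PhNTf2, −78 to 0 °C; then KN(SiMe3)2 (2 equiv), 0 °C to rt
Reagents that add atoms: none
Why: Only the CH2 between ring A and the carbonyl can be deprotonated (the diaryl ketone has no alpha hydrogen), so enolate O-triflation should give the (Z)-enol triflate, whose vinylic hydrogen lies anti to the triflate and is removed by further silylamide in an E2 elimination to the diarylalkyne, the hindered base neither adding to nor reducing the benzophenone.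

Step 7
Reactants: 16 {4'-methoxy-3-[(4-methoxyphenyl)ethynyl]-4-methylbiphenyl-2-yl}(4-methoxyphenyl)methanone; 17 4-bromoanisole
Product: 19 bis(4-methoxyphenyl){4'-methoxy-3-[(4-methoxyphenyl)ethynyl]-4-methylbiphenyl-2-yl}methanol, via 4-methoxyphenyllithium 18 (not isolated)
Conditions: 17, n-BuLi, THF, −78 °C; then 16, −78 to 0 °C; H2O
Reagents that add atoms: none
Why: Bromine–lithium exchange followed by 1,2-addition of the aryllithium to the only remaining, non-enolisable carbonyl should give the triaryl carbinol, with low temperature and a neutral water quench chosen to prevent alkoxide addition to the alkyne and ionisation of the carbinol.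

Step 8
Reactants: 19 bis(4-methoxyphenyl){4'-methoxy-3-[(4-methoxyphenyl)ethynyl]-4-methylbiphenyl-2-yl}methanol
Product: 21 Selaginellin U, via tetraphenol carbinol 20 (not isolated)
Conditions: BBr3 (8 equiv), CH2Cl2, −78 °C to rt; then H2O, 0 °C
Reagents that add atoms: none
Why: Lewis acid cleavage of the four aryl methyl ethers by BBr3 and hydrolysis should give the tetraphenolic triaryl carbinol, which loses water spontaneously through its doubly para-hydroxy-stabilised cation to form the quinone methide (fuchsone formation).

Compound list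
1 | 5-bromo-2-methylphenol | Cc1ccc(Br)cc1O | starting material
2 | 4-methoxyphenylboronic acid | COc1ccc(B(O)O)cc1 | starting material
3 | 5-(4-methoxyphenyl)-2-methylphenol | Cc1ccc(-c2ccc(OC)cc2)cc1O | intermediate
4 | 5-(4-methoxyphenyl)-2-methylphenyl N-isopropylcarbamate | Cc1ccc(-c2ccc(OC)cc2)cc1OC(=O)NC(C)C | intermediate
5 | 5-(4-methoxyphenyl)-2-methylphenyl N-isopropyl-N-(trimethylsilyl)carbamate (not isolated) | Cc1ccc(-c2ccc(OC)cc2)cc1OC(=O)N(C(C)C)[Si](C)(C)C | intermediate
6 | 2-lithio-3-(4-methoxyphenyl)-6-methylphenyl N-isopropyl-N-(trimethylsilyl)carbamate (not isolated) | Cc1ccc(-c2ccc(OC)cc2)c([Li])c1OC(=O)N(C(C)C)[Si](C)(C)C | intermediate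
7 | 3-(4-methoxyphenyl)-6-methyl-2-(trimethylsilyl)phenyl N-isopropyl-N-(trimethylsilyl)carbamate (not isolated) | Cc1ccc(-c2ccc(OC)cc2)c([Si](C)(C)C)c1OC(=O)N(C(C)C)[Si](C)(C)C | intermediate
8 | 3-(4-methoxyphenyl)-6-methyl-2-(trimethylsilyl)phenyl N-isopropylcarbamate | Cc1ccc(-c2ccc(OC)cc2)c([Si](C)(C)C)c1OC(=O)NC(C)C | intermediate
9 | 3-(4-methoxyphenyl)-6-methyl-2-(trimethylsilyl)phenol (not isolated) | Cc1ccc(-c2ccc(OC)cc2)c([Si](C)(C)C)c1O | intermediate
10 | 3-(4-methoxyphenyl)-6-methyl-2-(trimethylsilyl)phenyl triflate | Cc1ccc(-c2ccc(OC)cc2)c([Si](C)(C)C)c1OS(=O)(=O)C(F)(F)F | intermediate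
11 | 1,3-bis(4-methoxyphenyl)propane-1,3-dione | COc1ccc(C(=O)CC(=O)c2ccc(OC)cc2)cc1 | starting material
12 | 3-(4-methoxyphenyl)-6-methylbenzyne (not isolated) | CC1=CC=C(c2ccc(OC)cc2)C#C1 | intermediate
13 | cesium benzocyclobutenoxide: four-membered ring fused at C2–C3 of ring A, C(O−)(4-methoxyphenyl) on C3 and CH(4-methoxybenzoyl) on C2; racemic, mixture of diastereomers (not isolated) | Cc1ccc(-c3ccc(OC)cc3)c2c1C(C(=O)c1ccc(OC)cc1)C2([O-])c1ccc(OC)cc1.[Cs+] | intermediate
14 | 2-[4'-methoxy-2-(4-methoxybenzoyl)-4-methylbiphenyl-3-yl]-1-(4-methoxyphenyl)ethan-1-one | Cc1ccc(-c2ccc(OC)cc2)c(C(=O)c2ccc(OC)cc2)c1CC(=O)c1ccc(OC)cc1 | intermediate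
15 | (Z)-2-[4'-methoxy-2-(4-methoxybenzoyl)-4-methylbiphenyl-3-yl]-1-(4-methoxyphenyl)ethenyl triflate (not isolated) | Cc1ccc(-c2ccc(OC)cc2)c(C(=O)c2ccc(OC)cc2)c1/C=C(\OS(=O)(=O)C(F)(F)F)c1ccc(OC)cc1 | intermediate
16 | {4'-methoxy-3-[(4-methoxyphenyl)ethynyl]-4-methylbiphenyl-2-yl}(4-methoxyphenyl)methanone | Cc1ccc(-c2ccc(OC)cc2)c(C(=O)c2ccc(OC)cc2)c1C#Cc1ccc(OC)cc1 | intermediate
17 | 4-bromoanisole | COc1ccc(Br)cc1 | starting material
18 | 4-methoxyphenyllithium (not isolated) | COc1ccc([Li])cc1 | intermediate
19 | bis(4-methoxyphenyl){4'-methoxy-3-[(4-methoxyphenyl)ethynyl]-4-methylbiphenyl-2-yl}methanol | Cc1ccc(-c2ccc(OC)cc2)c(C(O)(c2ccc(OC)cc2)c2ccc(OC)cc2)c1C#Cc1ccc(OC)cc1 | intermediate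
20 | bis(4-hydroxyphenyl){4'-hydroxy-3-[(4-hydroxyphenyl)ethynyl]-4-methylbiphenyl-2-yl}methanol (not isolated) | Cc1ccc(-c2ccc(O)cc2)c(C(O)(c2ccc(O)cc2)c2ccc(O)cc2)c1C#Cc1ccc(O)cc1 | intermediate
21 | Selaginellin U, 4-[(4-hydroxyphenyl){4'-hydroxy-3-[(4-hydroxyphenyl)ethynyl]-4-methylbiphenyl-2-yl}methylidene]cyclohexa-2,5-dien-1-one | Cc1ccc(-c2ccc(O)cc2)c(C(=C2C=CC(=O)C=C2)c2ccc(O)cc2)c1C#Cc1ccc(O)cc1 | target

Total step count: 8. Longest linear sequence: 8 steps (1 to 21); compounds 2, 11 and 17 enter as purchased components.

Steps most likely to fail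

Step 5. The enolate may attack the aryne at C3 instead of C2 (poor regioselectivity), or the C3 aryl anion may be protonated before it closes onto the carbonyl, stopping at simple alpha-arylation of the diketone. The fallback drops the aryne and installs the two groups one after the other. It sets out from carbamate 4, which is lithiated exactly as in step 3 (through 5 and 6). Quenching 6 with N,4-dimethoxy-N-methylbenzamide should give, after aqueous work-up, 2-(4-methoxybenzoyl)-3-(4-methoxyphenyl)-6-methylphenyl N-isopropylcarbamate F1. Treatment with DBU and Et2NH in MeCN would release [3-hydroxy-4'-methoxy-4-methylbiphenyl-2-yl](4-methoxyphenyl)methanone F2, which is triflated in the same flask with PhNTf2 to 2-(4-methoxybenzoyl)-3-(4-methoxyphenyl)-6-methylphenyl triflate F3. Sonogashira coupling of F3 with 1-ethynyl-4-methoxybenzene (Pd(PPh3)2Cl2, CuI, Et3N, DMF, 70 °C) should then deliver alkynyl ketone 16, where the route is rejoined before step 7.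

Step 3. Lithiation may be diverted to the methyl group (lateral metalation), may be slow at the ring position flanked by the carbamate and the aryl group, or the base may attack the carbamate carbonyl. The fallback replaces C–H lithiation by halogen–lithium exchange. It sets out from phenol 3, which is brominated at its only free ortho position with NBS and catalytic i-Pr2NH in CH2Cl2 to give 2-bromo-3-(4-methoxyphenyl)-6-methylphenol F4. Silylation on oxygen with hexamethyldisilazane would give [2-bromo-3-(4-methoxyphenyl)-6-methylphenoxy]trimethylsilane F5. With n-BuLi in THF at −78 °C, bromine–lithium exchange and 1,3-migration of silicon from oxygen to carbon (retro-Brook rearrangement) should furnish silylphenol 9 as its lithium salt, which is triflated in the same flask with Tf2O. The route is rejoined at triflate 10.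

Step 6. The enolate oxygen may engage the neighbouring benzophenone carbonyl (closure toward isochromene or 2-benzopyrylium species) instead of being triflated, or the base may cleave the S–O bond of the enol triflate in place of eliminating it. The fallback avoids enolate chemistry altogether and sets out from diketone 14. Condensation of the unhindered benzyl ketone with semicarbazide hydrochloride and NaOAc in aqueous ethanol should give the semicarbazone of 14, F6. Oxidative cyclisation with SeO2 in acetic acid would give 5-[4'-methoxy-2-(4-methoxybenzoyl)-4-methylbiphenyl-3-yl]-4-(4-methoxyphenyl)-1,2,3-selenadiazole F7. Thermolysis of F7 in o-dichlorobenzene at about 180 °C extrudes nitrogen and selenium and should give alkynyl ketone 16, where the route is rejoined before step 7.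

Further compounds
F1 | step 5 | 2-(4-methoxybenzoyl)-3-(4-methoxyphenyl)-6-methylphenyl N-isopropylcarbamate | Cc1ccc(-c2ccc(OC)cc2)c(C(=O)c2ccc(OC)cc2)c1OC(=O)NC(C)C
F2 | step 5 | [3-hydroxy-4'-methoxy-4-methylbiphenyl-2-yl](4-methoxyphenyl)methanone | Cc1ccc(-c2ccc(OC)cc2)c(C(=O)c2ccc(OC)cc2)c1O
F3 | step 5 | 2-(4-methoxybenzoyl)-3-(4-methoxyphenyl)-6-methylphenyl triflate | Cc1ccc(-c2ccc(OC)cc2)c(C(=O)c2ccc(OC)cc2)c1OS(=O)(=O)C(F)(F)F
F4 | step 3 | 2-bromo-3-(4-methoxyphenyl)-6-methylphenol | Cc1ccc(-c2ccc(OC)cc2)c(Br)c1O
F5 | step 3 | [2-bromo-3-(4-methoxyphenyl)-6-methylphenoxy]trimethylsilane | Cc1ccc(-c2ccc(OC)cc2)c(Br)c1O[Si](C)(C)C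
F6 | step 6 | semicarbazone of 14 at the benzyl ketone (C=N geometry not defined) | Cc1ccc(-c2ccc(OC)cc2)c(C(=O)c2ccc(OC)cc2)c1CC(=NNC(N)=O)c1ccc(OC)cc1
F7 | step 6 | 5-[4'-methoxy-2-(4-methoxybenzoyl)-4-methylbiphenyl-3-yl]-4-(4-methoxyphenyl)-1,2,3-selenadiazole | Cc1ccc(-c2ccc(OC)cc2)c(C(=O)c2ccc(OC)cc2)c1C1=C(c2ccc(OC)cc2)N=N[Se]1
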